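**Strategy (guaiane numbering).** The C10 methyl carbon (C14) and the C7 carbinol carbon (C11), cis on the seven-membered ring, are tied together as the CH=CH bridge of a bicyclo[3.2.2]nonadienone. One catalytic asymmetric inverse-electron-demand Diels–Alder reaction between tropone (C1, C5, C6, C7, C10, C11, C14) and 1,1-diethoxyethene (C8, C9) forms C9–C10 and C7–C8 and fixes both bridgeheads. The cycloheptane of the target is therefore not the tropone ring; it is released when the C11=C14 bridge is cleaved, which leaves C14, C11 and O8 cis. The tropone carbonyl (C1) and enone (C5=C6) serve to annulate the cyclopentenone.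

Key step: step 2

Remark (labels): atoms carry the guaiane numbers of the target (C14 = methyl on C10, C11 = carbinol carbon on C7, C15 = methyl on C4); β is the face of the seven-membered ring that carries C14, C11 and O8.
Remark (ligand): the ligand enantiomer used in step 2 is the one that gives adduct 5.
Remark (C1): C1 is γ to the enone and epimerisable, so compounds 10–21 are carried as C1 epimers (no C1 descriptor in their SMILES) and C1 is fixed in step 11.

Step 1
Reactants: 1 3-nitrobutan-2-ol
Product: 2 (E)-2-nitrobut-2-ene
Conditions: phthalic anhydride (1.3 equiv), neat, 150–180 °C, 120 mbar, product distilled off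
Reagents that add atoms: none
Why: The half-phthalate of the β-nitro alcohol should eliminate thermally (dehydration of a Henry adduct) and the volatile nitroalkene distils out; no stereocentre is involved.

Step 2
Reactants: 3 tropone; 4 1,1-diethoxyethene
Product: 5 (1R,5S)-9,9-diethoxybicyclo[3.2.2]nona-3,6-dien-2-one
Conditions: AlMe3 (10 mol%), 3,3′-bis(triphenylsilyl)-1,1′-bi-2-naphthol (10 mol%, enantiomer chosen for the configuration of 5), 4 (2 equiv), CH2Cl2, −78 → −40 °C
Reagents that add atoms: none
Why: The aluminium Lewis acid binds the tropone oxygen and lowers the LUMO of the triene, so the nucleophilic CH2 terminus of 4 should bond to the α-carbon of tropone (C10) while the acetal carbon closes onto the carbon four atoms away (C7), either concertedly and asynchronously or by Mukaiyama–Michael addition followed by collapse of the oxocarbenium ion onto the dienolate. The closest known reaction type is the Lewis acid-catalysed inverse-electron-demand Diels–Alder reaction of tropones with ketene acetals, including its enantioselective variant with BINOL-derived aluminium catalysts. One ring is closed, the six-membered ring C7–C8–C9–C10–C14=C11, in a [4+2] mode across the 2,5-positions of tropone, which turns the monocycle into the bicyclo[3.2.2]nonadienone. The two new stereocentres are the bridgeheads C10 and C7: their relative configuration is fixed by the bicycle and their absolute configuration by the chiral ligand, which selects one of the two enantiotopic faces of a diene unit of tropone. The step needs periselectivity for [4+2] over [8+2], secured by the bulky oxophilic Lewis acid that keeps the carbonyl oxygen occupied, and regioselectivity (CH2 to the α-carbon), which follows from the polarisation of both partners. The feature exploited is that C14 and C11 are adjacent ring carbons of tropone, so their cis relationship in the target is built in.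

Step 3
Reactants: 5 (1R,5S)-9,9-diethoxybicyclo[3.2.2]nona-3,6-dien-2-one; 2 (E)-2-nitrobut-2-ene
Product: 8 (1R,5R)-3-(3-oxobutan-2-yl)bicyclo[3.2.2]non-8-ene-2,6-dione, via lithium enolate 6 (not isolated), via lithium nitronate 7 (not isolated)
Conditions: LiBH(s-Bu)3 (1.05 equiv), THF, −78 °C; 2 (1.3 equiv), −78 → −30 °C; then poured into 3 M aq. HCl, 0 → 20 °C
Reagents that add atoms: water, O
Why: Hydride should add to C6 of the β-unsubstituted enone (conjugate reduction), the regiodefined enolate adds through C5 to the nitroalkene (Michael addition), and the acid quench converts the nitronate into the C3 ketone (Nef reaction) and hydrolyses the C8 ketal; the new centres at C4 and C5 are destroyed in step 4.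

Step 4
Reactants: 8 (1R,5R)-3-(3-oxobutan-2-yl)bicyclo[3.2.2]non-8-ene-2,6-dione
Product: 10 (7αH,10αH)-12,13-dinor-11,14-cycloguaia-4,11(14)-diene-3,8-dione, via 1(2)-enone 9 (not isolated)
Conditions: KOH (2 equiv), MeOH, 60 °C
Reagents that add atoms: none
Why: Intramolecular aldol condensation of the methyl ketone (C2) onto the C1 carbonyl closes ring A, and the first-formed 1(2)-enone should be transposed through its dienolates into the more substituted 2-methylcyclopent-2-enone (C4=C5); the C1 hydrogen is installed reversibly, so no C1 control is claimed here.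

Step 5
Reactants: 10 (7αH,10αH)-12,13-dinor-11,14-cycloguaia-4,11(14)-diene-3,8-dione
Product: 11 (7αH,10αH)-8α-hydroxy-12,13-dinor-11,14-cycloguaia-4,11(14)-dien-3-one
Conditions: NaBH4 (1 equiv), MeOH/CH2Cl2 (1:1), −78 °C
Reagents that add atoms: none
Why: The strained saturated C8 ketone should be reduced much faster than the conjugated tetrasubstituted cyclopentenone, and hydride should enter from the open face beside the CH=CH bridge (the C6 methylene of the three-atom bridge shields the other face), which places the hydroxyl on the α face (substrate-controlled 1,2-reduction).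

Step 6
Reactants: 11 (7αH,10αH)-8α-hydroxy-12,13-dinor-11,14-cycloguaia-4,11(14)-dien-3-one
Product: 13 (7αH,10αH)-8β-hydroxy-12,13-dinor-11,14-cycloguaia-4,11(14)-dien-3-one, via formate 12 (not isolated)
Conditions: PPh3, DIAD, HCO2H, THF, 0 → 20 °C; then K2CO3 (cat.), MeOH, 0 °C
Reagents that add atoms: formic acid, O=CO
Why: In the Mitsunobu reaction formate should displace the oxyphosphonium group by SN2 from the same open face, inverting C8 to the β (bridge-side) configuration; the formate is then removed by mild methanolysis.

Step 7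
Reactants: 13 (7αH,10αH)-8β-hydroxy-12,13-dinor-11,14-cycloguaia-4,11(14)-dien-3-one
Product: 16 (7αH,10αH)-8β,14-epoxy-14-hydroxy-3-oxo-12,13-dinorguai-4-en-11-al, via triol 14 (not isolated), via hydroxy dialdehyde 15 (not isolated)
Conditions: OsO4 (2 mol%), NaIO4 (4 equiv), 2,6-lutidine (2 equiv), 1,4-dioxane/H2O (3:1), 20 °C
Reagents that add atoms: osmium tetroxide, O=[Os](=O)(=O)=O (catalytic; its oxygen is replenished by sodium periodate, [Na+].[O-]I(=O)(=O)=O)
Why: OsO4 should dihydroxylate only the strained CH=CH bridge (the tetrasubstituted enone is inert) and periodate cleaves the cis-diol (Lemieux–Johnson oxidation); because C14, C11 and O8 sit on one face, the C14 aldehyde is captured by the 8β-hydroxyl as a five-membered lactol whereas C11 cannot be, which differentiates the two aldehydes without a protecting group.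

Step 8
Reactants: 16 (7αH,10αH)-8β,14-epoxy-14-hydroxy-3-oxo-12,13-dinorguai-4-en-11-al
Product: 18 methyl (7αH,10αH)-8β,14-epoxy-14-hydroxy-3-oxo-12,13-dinorguai-4-en-11-oate, via lactol acid 17 (not isolated)
Conditions: NaClO2, NaH2PO4, 2-methylbut-2-ene, t-BuOH/H2O, 0 → 20 °C; then Me3SiCHN2, PhMe/MeOH, 0 °C
Reagents that add atoms: sodium chlorite, [Na+].[O-]Cl=O; trimethylsilyldiazomethane, C[Si](C)(C)C=[N+]=[N-]
Why: Pinnick oxidation should convert the free C11 aldehyde into the acid under buffered conditions that neither epimerise C7 nor open the lactol, and the diazo reagent esterifies the acid; no stereocentre changes.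

Step 9
Reactants: 18 methyl (7αH,10αH)-8β,14-epoxy-14-hydroxy-3-oxo-12,13-dinorguai-4-en-11-oate
Product: 20 methyl (7αH,10αH)-8β-hydroxy-3-oxo-12,13-dinorguai-4-en-11-oate, via tosylhydrazone 19 (not isolated)
Conditions: TsNHNH2 (1.05 equiv), THF, 20 °C; then catecholborane (3 equiv), CHCl3, 0 °C; then NaOAc·3H2O, 60 °C
Reagents that add atoms: none
Why: The lactol should react through its open hydroxy aldehyde form with tosylhydrazide, and hydride reduction of the tosylhydrazone followed by acetate-induced loss of sulfinate and N2 (Caglioti-type deoxygenation) turns C14 into the methyl group without touching C10, the s-trans cyclopentenone or the ester.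

Step 10
Reactants: 20 methyl (7αH,10αH)-8β-hydroxy-3-oxo-12,13-dinorguai-4-en-11-oate
Product: 21 (7αH,10αH)-8β,11-dihydroxyguai-4-en-3-one
Conditions: LiN(SiMe3)2 (2.05 equiv), THF, −78 °C; then MeMgBr (4 equiv), −78 → 0 °C; aq. NH4Cl
Reagents that add atoms: methylmagnesium bromide, C[Mg]Br
Why: The hydroxyl and the enone are first converted into the lithium alkoxide and the cross-conjugated C2 lithium enolate, which shields the ketone, so the Grignard reagent should add twice to the ester only (ester to tertiary carbinol); protonation on work-up returns the enone.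

Step 11
Reactants: 21 (7αH,10αH)-8β,11-dihydroxyguai-4-en-3-one
Product: 22 (1R,7S,8R,10S)-8,11-dihydroxyguai-4-en-3-one
Conditions: NaOMe (0.3 equiv), MeOH, 20 °C
Reagents that add atoms: none
Why: Methoxide reversibly removes the γ-proton at C1 (extended dienolate), and the mixture is expected to settle on the epimer in which the C1–C2 bond is trans to the C10 methyl group (1β-H); C7, C8 and C10 are not acidic and stay untouched.

Step 12
Reactants: 22 (1R,7S,8R,10S)-8,11-dihydroxyguai-4-en-3-one
Product: 23 (1R,7S,8R,10S)-11-hydroxy-8-(methacryloyloxy)guai-4-en-3-one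
Conditions: methacryloyl chloride (1.3 equiv), Et3N, DMAP (cat.), CH2Cl2, 0 °C
Reagents that add atoms: methacryloyl chloride, C=C(C)C(=O)Cl
Why: DMAP-catalysed acylation should be selective for the secondary 8β-hydroxyl, the tertiary C11 hydroxyl being unreactive under these conditions.

Step 13
Reactants: 23 (1R,7S,8R,10S)-11-hydroxy-8-(methacryloyloxy)guai-4-en-3-one
Product: 24 (1R,7S,8R,10S)-11-acetoxy-8-(methacryloyloxy)guai-4-en-3-one
Conditions: Ac2O (3 equiv), Sc(OTf)3 (5 mol%), MeCN, −20 °C
Reagents that add atoms: acetic anhydride, CC(=O)OC(C)=O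
Why: Lewis acid-activated acetic anhydride should acetylate the hindered tertiary alcohol at low temperature, where neither elimination nor acyl migration is expected to compete.

**Compound list**

1 | 3-nitrobutan-2-ol (diastereomer mixture) | CC(O)C(C)[N+](=O)[O-] | starting material
2 | (E)-2-nitrobut-2-ene | C/C=C(\C)[N+](=O)[O-] | intermediate
3 | tropone (cyclohepta-2,4,6-trien-1-one) | O=C1C=CC=CC=C1 | starting material
4 | 1,1-diethoxyethene | C=C(OCC)OCC | starting material
5 | (1R,5S)-9,9-diethoxybicyclo[3.2.2]nona-3,6-dien-2-one | CCOC1(OCC)C[C@H]3C(=O)C=C[C@@H]1C=C3 | intermediate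
6 | lithium enolate (C1–OLi, C1=C5) of the 5,6-dihydro derivative of 5 | CCOC1(OCC)C[C@H]3C(O[Li])=CC[C@@H]1C=C3 | intermediate
7 | lithium nitronate of 9,9-diethoxy-3-(3-nitrobutan-2-yl)bicyclo[3.2.2]non-6-en-2-one | CCOC1(OCC)C[C@H]3C(=O)C(C(C)C(C)=[N+]([O-])[O-])C[C@@H]1C=C3.[Li+] | intermediate
8 | (1R,5R)-3-(3-oxobutan-2-yl)bicyclo[3.2.2]non-8-ene-2,6-dione (epimers at C3 and in the side chain) | O=C1C[C@H]3C(=O)C(C(C)C(C)=O)C[C@@H]1C=C3 | intermediate
9 | (7αH,10αH)-12,13-dinor-11,14-cycloguaia-1,11(14)-diene-3,8-dione | O=C1C[C@H]3C2=CC(=O)C(C)C2C[C@@H]1C=C3 | intermediate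
10 | (7αH,10αH)-12,13-dinor-11,14-cycloguaia-4,11(14)-diene-3,8-dione | O=C1C[C@H]3C2CC(=O)C(C)=C2C[C@@H]1C=C3 | intermediate
11 | (7αH,10αH)-8α-hydroxy-12,13-dinor-11,14-cycloguaia-4,11(14)-dien-3-one | O[C@H]1C[C@H]3C2CC(=O)C(C)=C2C[C@@H]1C=C3 | intermediate
12 | 8β-formate of 13 | O=CO[C@@H]1C[C@H]3C2CC(=O)C(C)=C2C[C@@H]1C=C3 | intermediate
13 | (7αH,10αH)-8β-hydroxy-12,13-dinor-11,14-cycloguaia-4,11(14)-dien-3-one | O[C@@H]1C[C@H]3C2CC(=O)C(C)=C2C[C@@H]1C=C3 | intermediate
14 | 8β,11,14-trihydroxy-12,13-dinor-11,14-cycloguai-4-en-3-one | O[C@@H]1C[C@H]3C2CC(=O)C(C)=C2C[C@@H]1C(O)C3O | intermediate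
15 | 8β-hydroxy-3-oxo-12,13-dinorguai-4-ene-11,14-dial | O[C@@H]1C[C@H](C=O)C2CC(=O)C(C)=C2C[C@@H]1C=O | intermediate
16 | (7αH,10αH)-8β,14-epoxy-14-hydroxy-3-oxo-12,13-dinorguai-4-en-11-al (lactol, anomers) | O1[C@@H]2C[C@H](C1O)C3CC(=O)C(C)=C3C[C@@H]2C=O | intermediate
17 | (7αH,10αH)-8β,14-epoxy-14-hydroxy-3-oxo-12,13-dinorguai-4-en-11-oic acid | O1[C@@H]2C[C@H](C1O)C3CC(=O)C(C)=C3C[C@@H]2C(=O)O | intermediate
18 | methyl (7αH,10αH)-8β,14-epoxy-14-hydroxy-3-oxo-12,13-dinorguai-4-en-11-oate | O1[C@@H]2C[C@H](C1O)C3CC(=O)C(C)=C3C[C@@H]2C(=O)OC | intermediate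
19 | methyl 8β-hydroxy-3-oxo-14-(tosylhydrazono)-12,13-dinorguai-4-en-11-oate | O[C@@H]1C[C@H](C=NNS(=O)(=O)c3ccc(C)cc3)C2CC(=O)C(C)=C2C[C@@H]1C(=O)OC | intermediate
20 | methyl (7αH,10αH)-8β-hydroxy-3-oxo-12,13-dinorguai-4-en-11-oate | O[C@@H]1C[C@H](C)C2CC(=O)C(C)=C2C[C@@H]1C(=O)OC | intermediate
21 | (7αH,10αH)-8β,11-dihydroxyguai-4-en-3-one (C1 epimers) | O[C@@H]1C[C@H](C)C2CC(=O)C(C)=C2C[C@@H]1C(C)(C)O | intermediate
22 | (1R,7S,8R,10S)-8,11-dihydroxyguai-4-en-3-one (1βH,7αH,10αH; 8β-OH) | O[C@@H]1C[C@H](C)[C@H]2CC(=O)C(C)=C2C[C@@H]1C(C)(C)O | intermediate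
23 | (1R,7S,8R,10S)-11-hydroxy-8-(methacryloyloxy)guai-4-en-3-one | C=C(C)C(=O)O[C@@H]1C[C@H](C)[C@H]2CC(=O)C(C)=C2C[C@@H]1C(C)(C)O | intermediate
24 | (1R,7S,8R,10S)-11-acetoxy-8-(methacryloyloxy)guai-4-en-3-one | C=C(C)C(=O)O[C@@H]1C[C@H](C)[C@H]2CC(=O)C(C)=C2C[C@@H]1C(C)(C)OC(C)=O | target

**Totals.** Total step count: 13. Longest linear sequence: 12 steps (3 → 24, steps 2–13).

**Steps most likely to fail**

Step 10. Incomplete or reversible enolisation would let the Grignard reagent add to the enone carbonyl, and ester enolisation could epimerise C7. The fallback protects the enone by a redox detour. It sets out from 20: Luche reduction (NaBH4, CeCl3·7H2O, MeOH, −40 °C) should give the allylic alcohol methyl 3,8β-dihydroxy-12,13-dinorguai-4-en-11-oate F1. Excess MeMgBr then converts the ester into the carbinol, giving guai-4-ene-3,8β,11-triol F2. MnO2 in CH2Cl2 oxidises only the allylic alcohol and the path comes back to the route at 21.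

Step 6. SN2 displacement at a bridge carbon next to a bridgehead may be slow, so elimination towards C9 or participation of the CH=CH bridge (retention, skeletal rearrangement) could take over. The fallback replaces substrate-controlled reduction plus inversion by a reagent-controlled reduction. It sets out from 10: a screened ketoreductase (NADPH, isopropanol, buffer, 30 °C) should reduce only the C8 ketone and deliver hydride from the face of the three-atom bridge, and the path comes back to the route at 13; it makes no compound outside the list (none F0).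

Step 11. The position of the C1 equilibrium in the flexible hydroazulene is the least secure prediction of the route; it may be unselective or favour the 1α-H epimer. The fallback sets C1 kinetically in the rigid tricycle instead. It sets out from 13: KOt-Bu in t-BuOH/THF followed by a cold AcOH quench should give the deconjugated (7αH,10αH)-8β-hydroxy-12,13-dinor-11,14-cycloguaia-1(5),11(14)-dien-3-one F3. Oxalic acid in CH2Cl2 then reconjugates it with protonation of C1 from the open face beside the CH=CH bridge, giving (1βH,7αH,10αH)-8β-hydroxy-12,13-dinor-11,14-cycloguaia-4,11(14)-dien-3-one F4, which is 13 as a single C1 epimer. Steps 7–10 are run on it as written (none uses an equilibrating base) and the path comes back to the route at 22, step 11 being omitted.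

**Further compounds**

F1 | step 10 | methyl 3,8β-dihydroxy-12,13-dinorguai-4-en-11-oate | O[C@@H]1C[C@H](C)C2CC(O)C(C)=C2C[C@@H]1C(=O)OC
F2 | step 10 | guai-4-ene-3,8β,11-triol | O[C@@H]1C[C@H](C)C2CC(O)C(C)=C2C[C@@H]1C(C)(C)O
F0 | step 6 | none | none
F3 | step 11 | (7αH,10αH)-8β-hydroxy-12,13-dinor-11,14-cycloguaia-1(5),11(14)-dien-3-one | O[C@@H]1C[C@H]3C2=C(C(C)C(=O)C2)C[C@@H]1C=C3
F4 | step 11 | (1βH,7αH,10αH)-8β-hydroxy-12,13-dinor-11,14-cycloguaia-4,11(14)-dien-3-one | O[C@@H]1C[C@H]3[C@H]2CC(=O)C(C)=C2C[C@@H]1C=C3
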